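**Retrosynthetic overview**
1. The target is a trans-(3R,4R)-3,4-dibenzyl-γ-butyrolactone. The lactone (O1–C2–C3–C4–C5) is the only ring to be built and is closed in the key step; both arene rings are bought.
2. Last disconnection: the exocyclic benzylic CH2 (C7′) between C4 and the 3,4,5-trimethoxyphenyl ring is carried as an aryl ketone and removed at the end by hydrogenolysis.
3. Key disconnection, C4–C5 and O1–C2: C5 is an isolated OCH2 carbon bonded only to O1 and C4, so it is a formaldehyde carbon. The C7′ ketone makes C4 an enolizable α-carbon that can attack CH2=O, and the new CH2OH closes onto the C2 carboxyl. This leads back to an (R)-2-benzyl-4-aryl-4-oxobutanoic acid.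
4. C3–C4 bond: Evans alkylation of the 3-(3,4-dimethoxyphenyl)propanoyl imide of (S)-4-benzyloxazolidin-2-one with 3,4,5-trimethoxyphenacyl bromide sets C3 as R. C4 is later set from C3 by equilibration to the trans lactone.

Key step: step 4

Assumption: the trans keto lactone is taken to be the thermodynamically preferred C4 epimer, as is general for 3,4-disubstituted γ-butyrolactones; all starting materials, including 37% aqueous formaldehyde, are taken as commercial.

**Step 1**
Reactants: 1 3-(3,4-dimethoxyphenyl)propanoic acid; 2 (S)-4-benzyloxazolidin-2-one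
Product: 4 (S)-4-benzyl-3-[3-(3,4-dimethoxyphenyl)propanoyl]oxazolidin-2-one, via mixed pivalic anhydride 3 (not isolated)
Conditions: t-BuCOCl, Et3N, THF, −20 °C; then LiCl, 2, −20 °C → rt
Reagents that add atoms: none
Why: Mixed-anhydride N-acylation of an oxazolidinone, in which the LiCl-activated, Et3N-deprotonated oxazolidinone attacks the unhindered arylpropanoyl carbonyl of 3 and not the tert-butyl-shielded one; no stereocentre is formed and that of 2 is untouched.

**Step 2**
Reactants: 4 (S)-4-benzyl-3-[3-(3,4-dimethoxyphenyl)propanoyl]oxazolidin-2-one; 5 2-bromo-1-(3,4,5-trimethoxyphenyl)ethanone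
Product: 7 (S)-4-benzyl-3-[(R)-2-(3,4-dimethoxybenzyl)-4-oxo-4-(3,4,5-trimethoxyphenyl)butanoyl]oxazolidin-2-one, via sodium Z-enolate 6 (not isolated)
Conditions: NaN(SiMe3)2 (1.1 equiv), THF, −78 °C; then 5 (1.3 equiv) in THF, −78 → −40 °C; AcOH quench
Reagents that add atoms: none
Why: Evans asymmetric alkylation, in which the sodium-chelated Z-enolate 6 has one face screened by the C4 benzyl group of the auxiliary, so the highly SN2-reactive phenacyl bromide 5 should attack Cα from the opposite (Si) face and set the new centre as R.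

**Step 3**
Reactants: 7 (S)-4-benzyl-3-[(R)-2-(3,4-dimethoxybenzyl)-4-oxo-4-(3,4,5-trimethoxyphenyl)butanoyl]oxazolidin-2-one
Product: 9 (R)-2-(3,4-dimethoxybenzyl)-4-oxo-4-(3,4,5-trimethoxyphenyl)butanoic acid, via peroxy acid 8 (not isolated)
Conditions: LiOH·H2O, 30% H2O2, THF/H2O (3:1), 0 °C; then aq Na2SO3; then 1 M HCl to pH 2
Reagents that add atoms: hydrogen peroxide, OO (delivered as LiOOH; one of its oxygens ends as the carboxyl OH oxygen)
Why: Hydroperoxide cleavage of an Evans imide, in which LiOOH attacks the exocyclic acyl carbonyl selectively, releasing recoverable auxiliary 2 and peroxy acid 8 that sulfite reduces to 9; at 0 °C the α-centre should not epimerize and the aryl ketone should not be oxidized.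

**Step 4**
Reactants: 9 (R)-2-(3,4-dimethoxybenzyl)-4-oxo-4-(3,4,5-trimethoxyphenyl)butanoic acid; 10 formaldehyde
Product: 13 (3R,4R)-3-(3,4-dimethoxybenzyl)-4-(3,4,5-trimethoxybenzoyl)dihydrofuran-2(3H)-one, via hydroxymethyl keto acid 11 (not isolated), via cis keto lactone 12 (not isolated)
Conditions: NaOH (2.2 equiv), 37% aq CH2O (1.2 equiv), H2O/THF, 0 °C → rt; then 2 M HCl to pH 1, 40 °C; then DBU (0.1 equiv), CH2Cl2, rt
Reagents that add atoms: none
Why: Hydroxide turns 9 into its carboxylate and reversibly enolizes the aryl ketone at the only acidic C–H position, the CH2 between the carbonyl and the stereocentre (future C4); this enolate adds to formaldehyde in a crossed aldol (Tollens-type hydroxymethylation), forming C4–C5 and giving hydroxy acid 11. The closest known reaction is the base-mediated hydroxymethylation–lactonization of β-aroylpropionic acids to β-aroyl-γ-butyrolactones. On acidification the primary hydroxyl attacks the carboxyl carbon in a 5-exo-trig acyl substitution, forming O1–C2 and the only ring that has to be built. C4 is the new stereocentre; it stays enolizable because it is α to the ketone, so it is set under thermodynamic control by the C3 benzyl group, and the portion that closes as cis lactone 12 is epimerized by catalytic DBU to trans lactone 13. The step needs a single hydroxymethylation at C4 and retention at C3: C3 is α to a carboxylate throughout the basic stage and should not be deprotonated, and after the first addition C4 is a hindered tertiary centre next to the C3 branch, so with only a slight excess of formaldehyde at low temperature a second addition or dehydration should stay minor.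

**Step 5**
Reactants: 13 (3R,4R)-3-(3,4-dimethoxybenzyl)-4-(3,4,5-trimethoxybenzoyl)dihydrofuran-2(3H)-one
Product: 15 (3R,4R)-3-(3,4-dimethoxybenzyl)-4-(3,4,5-trimethoxybenzyl)dihydrofuran-2(3H)-one, via benzylic carbinol 14 (not isolated)
Conditions: H2 (3 atm), Pd/C (10% Pd), AcOH, HClO4 (cat.), rt
Reagents that add atoms: none
Why: Acid-promoted benzylic hydrogenolysis of an electron-rich aryl ketone over Pd/C, in which the carbonyl is reduced to carbinol 14 and its benzylic C–O bond, ionized with the help of HClO4 and the para-methoxy group, is cleaved to CH2; C3 and C4 are not involved, and the lactone and aryl ethers should be inert.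

**Compound list**
1 | 3-(3,4-dimethoxyphenyl)propanoic acid | OC(=O)CCc1ccc(OC)c(OC)c1 | starting material
2 | (S)-4-benzyloxazolidin-2-one | O=C1N[C@@H](Cc2ccccc2)CO1 | starting material
3 | 3-(3,4-dimethoxyphenyl)propanoic pivalic anhydride (not isolated) | COc1ccc(CCC(=O)OC(=O)C(C)(C)C)cc1OC | intermediate
4 | (S)-4-benzyl-3-[3-(3,4-dimethoxyphenyl)propanoyl]oxazolidin-2-one | COc1ccc(CCC(=O)N2C(=O)OC[C@@H]2Cc2ccccc2)cc1OC | intermediate
5 | 2-bromo-1-(3,4,5-trimethoxyphenyl)ethanone | COc1cc(C(=O)CBr)cc(OC)c1OC | starting material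
6 | sodium (1Z)-1-[(4S)-4-benzyl-2-oxooxazolidin-3-yl]-3-(3,4-dimethoxyphenyl)prop-1-en-1-olate (not isolated) | COc1ccc(C/C=C(\[O-])N2C(=O)OC[C@@H]2Cc2ccccc2)cc1OC.[Na+] | intermediate
7 | (S)-4-benzyl-3-[(R)-2-(3,4-dimethoxybenzyl)-4-oxo-4-(3,4,5-trimethoxyphenyl)butanoyl]oxazolidin-2-one | COc1ccc(C[C@H](CC(=O)c2cc(OC)c(OC)c(OC)c2)C(=O)N2C(=O)OC[C@@H]2Cc2ccccc2)cc1OC | intermediate
8 | (R)-2-(3,4-dimethoxybenzyl)-4-oxo-4-(3,4,5-trimethoxyphenyl)butaneperoxoic acid (not isolated) | COc1ccc(C[C@H](CC(=O)c2cc(OC)c(OC)c(OC)c2)C(=O)OO)cc1OC | intermediate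
9 | (R)-2-(3,4-dimethoxybenzyl)-4-oxo-4-(3,4,5-trimethoxyphenyl)butanoic acid | COc1ccc(C[C@H](CC(=O)c2cc(OC)c(OC)c(OC)c2)C(=O)O)cc1OC | intermediate
10 | formaldehyde | C=O | starting material
11 | (2R)-2-(3,4-dimethoxybenzyl)-3-(hydroxymethyl)-4-oxo-4-(3,4,5-trimethoxyphenyl)butanoic acid, both C3 epimers (not isolated) | COc1ccc(C[C@H](C(CO)C(=O)c2cc(OC)c(OC)c(OC)c2)C(=O)O)cc1OC | intermediate
12 | (3R,4S)-3-(3,4-dimethoxybenzyl)-4-(3,4,5-trimethoxybenzoyl)dihydrofuran-2(3H)-one, cis epimer formed beside 13 on lactonization and epimerized to it (not isolated) | COc1ccc(C[C@H]2C(=O)OC[C@H]2C(=O)c2cc(OC)c(OC)c(OC)c2)cc1OC | intermediate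
13 | (3R,4R)-3-(3,4-dimethoxybenzyl)-4-(3,4,5-trimethoxybenzoyl)dihydrofuran-2(3H)-one | COc1ccc(C[C@H]2C(=O)OC[C@@H]2C(=O)c2cc(OC)c(OC)c(OC)c2)cc1OC | intermediate
14 | (3R,4R)-3-(3,4-dimethoxybenzyl)-4-[hydroxy(3,4,5-trimethoxyphenyl)methyl]dihydrofuran-2(3H)-one, both carbinol epimers (not isolated) | COc1ccc(C[C@H]2C(=O)OC[C@@H]2C(O)c2cc(OC)c(OC)c(OC)c2)cc1OC | intermediate
15 | (3R,4R)-3-(3,4-dimethoxybenzyl)-4-(3,4,5-trimethoxybenzyl)dihydrofuran-2(3H)-one | COc1ccc(C[C@H]2C(=O)OC[C@@H]2Cc2cc(OC)c(OC)c(OC)c2)cc1OC | target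

**Total step count:** 5
**Longest linear sequence:** 5 steps (from 1 to 15)

**Steps most likely to fail**

1. Step 4. A second formaldehyde could add at C4. The aldol could also dehydrate in base to an α-methylene ketone, whose double bond can migrate and erase C3. Convergence of C4 to trans may be incomplete. The fallback sets out from 9 and returns at 13, and replaces the basic aldol with a Lewis-acid aldol of a preformed enol silane. Acid 9 would be O-methylated (MeI, KHCO3, DMF, rt) to methyl (R)-2-(3,4-dimethoxybenzyl)-4-oxo-4-(3,4,5-trimethoxyphenyl)butanoate F1. Soft enolization of the ketone (Me3SiOTf, Et3N, CH2Cl2, 0 °C) should give methyl (2R,3Z)-2-(3,4-dimethoxybenzyl)-4-(3,4,5-trimethoxyphenyl)-4-(trimethylsilyloxy)but-3-enoate F2. A Mukaiyama aldol with aqueous formaldehyde (Yb(OTf)3 cat., THF/H2O, rt) should add exactly one CH2OH, because the product is no longer a donor under non-basic conditions, giving methyl (2R)-2-(3,4-dimethoxybenzyl)-3-(hydroxymethyl)-4-oxo-4-(3,4,5-trimethoxyphenyl)butanoate F3 as both C3 epimers. p-TsOH (cat.) in warm toluene should close the lactone with loss of methanol, and catalytic DBU in CH2Cl2 should converge C4 to 13.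

2. Step 2. Proton transfer from the acidic bromo ketone, or from the more acidic γ-keto imide product, to the enolate could stall conversion. Addition to the ketone carbonyl (Darzens-type) or a second alkylation could compete with the SN2 reaction. The fallback sets out from 4 and returns at 7, and builds the aryl ketone by cross-coupling instead of alkylation. Enolate 6 would be alkylated with tert-butyl bromoacetate (THF, −78 °C) to give tert-butyl (3R)-3-{[(4S)-4-benzyl-2-oxooxazolidin-3-yl]carbonyl}-4-(3,4-dimethoxyphenyl)butanoate F4. CF3CO2H in CH2Cl2 should remove the tert-butyl group to give (3R)-3-{[(4S)-4-benzyl-2-oxooxazolidin-3-yl]carbonyl}-4-(3,4-dimethoxyphenyl)butanoic acid F5. Steglich thioesterification (PhSH, EDC·HCl, DMAP cat., CH2Cl2) should give S-phenyl (3R)-3-{[(4S)-4-benzyl-2-oxooxazolidin-3-yl]carbonyl}-4-(3,4-dimethoxyphenyl)butanethioate F6. Liebeskind–Srogl coupling with 3,4,5-trimethoxyphenylboronic acid should then deliver 7 under neutral conditions that leave the imide and its α-centre alone. The coupling uses Pd2(dba)3 (cat., zerovalent palladium), tris(2-furyl)phosphine and copper thiophene-2-carboxylate Cu(O2C-C4H3S) (monovalent copper) in THF at 50 °C.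

3. Step 5. The reduction could stall at the carbinol, because the twisted 4-methoxy group of the trimethoxyphenyl ring stabilizes the benzylic cation only moderately. The lactone acyl group could migrate to the benzylic hydroxyl, and forcing conditions could saturate an arene. The fallback sets out from 13 and returns at 15, and removes the carbonyl by a Mozingo sequence that needs no benzylic cation. Ethane-1,2-dithiol with BF3·OEt2 (CH2Cl2, rt) should give (3R,4R)-3-(3,4-dimethoxybenzyl)-4-[2-(3,4,5-trimethoxyphenyl)-1,3-dithiolan-2-yl]dihydrofuran-2(3H)-one F7. Desulfurization with Raney Ni in ethanol at reflux should then give 15, with C3 and C4 untouched.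

**Further compounds**
F1 | step 4 | methyl (R)-2-(3,4-dimethoxybenzyl)-4-oxo-4-(3,4,5-trimethoxyphenyl)butanoate | COc1ccc(C[C@H](CC(=O)c2cc(OC)c(OC)c(OC)c2)C(=O)OC)cc1OC
F2 | step 4 | methyl (2R,3Z)-2-(3,4-dimethoxybenzyl)-4-(3,4,5-trimethoxyphenyl)-4-(trimethylsilyloxy)but-3-enoate | COc1ccc(C[C@H](/C=C(\O[Si](C)(C)C)c2cc(OC)c(OC)c(OC)c2)C(=O)OC)cc1OC
F3 | step 4 | methyl (2R)-2-(3,4-dimethoxybenzyl)-3-(hydroxymethyl)-4-oxo-4-(3,4,5-trimethoxyphenyl)butanoate, both C3 epimers | COc1ccc(C[C@H](C(CO)C(=O)c2cc(OC)c(OC)c(OC)c2)C(=O)OC)cc1OC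
F4 | step 2 | tert-butyl (3R)-3-{[(4S)-4-benzyl-2-oxooxazolidin-3-yl]carbonyl}-4-(3,4-dimethoxyphenyl)butanoate | COc1ccc(C[C@H](CC(=O)OC(C)(C)C)C(=O)N2C(=O)OC[C@@H]2Cc2ccccc2)cc1OC
F5 | step 2 | (3R)-3-{[(4S)-4-benzyl-2-oxooxazolidin-3-yl]carbonyl}-4-(3,4-dimethoxyphenyl)butanoic acid | COc1ccc(C[C@H](CC(=O)O)C(=O)N2C(=O)OC[C@@H]2Cc2ccccc2)cc1OC
F6 | step 2 | S-phenyl (3R)-3-{[(4S)-4-benzyl-2-oxooxazolidin-3-yl]carbonyl}-4-(3,4-dimethoxyphenyl)butanethioate | COc1ccc(C[C@H](CC(=O)Sc2ccccc2)C(=O)N2C(=O)OC[C@@H]2Cc2ccccc2)cc1OC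
F7 | step 5 | (3R,4R)-3-(3,4-dimethoxybenzyl)-4-[2-(3,4,5-trimethoxyphenyl)-1,3-dithiolan-2-yl]dihydrofuran-2(3H)-one | COc1ccc(C[C@H]2C(=O)OC[C@@H]2C2(c3cc(OC)c(OC)c(OC)c3)SCCS2)cc1OC
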